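The C2–C6 segment of the heptane chain, with its anti pair of C–O bonds at C3 (acetate) and C5 (hydroxyl) around the C4 methylene, is taken from the five-membered ring of trans-4-acetoxycyclopent-2-en-1-ol: the ring CH2 is C4, the two carbinol carbons are C5 and C3, and the ring alkene carbons become C6 and C2. One ring-opening cross-metathesis with excess 3,4-bis(benzyloxy)styrene cleaves that alkene and forms C1=C2 and C6=C7, attaching both protected catechol rings without touching either stereocentre. The precursor is the (1S,4S) monoacetate, reached by Mitsunobu inversion of the commercial (1R,4S)-cis monoacetate; two hydrogenations finish.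

Key step: step 4

Remark: the (1R,4S) enantiomer of cis-4-acetoxycyclopent-2-en-1-ol is assumed to be commercial in enantiopure form; the (3S,5S) label of the diene and the (3R,5R) label of the target describe the same spatial arrangement, the switch coming only from the CIP ranking of C2/C6 against C4.

Step 1
Reactants: 1 3,4-bis(benzyloxy)benzaldehyde; 2 methyltriphenylphosphonium bromide
Product: 4 3,4-bis(benzyloxy)styrene, via methylenetriphenylphosphorane 3 (not isolated)
Conditions: 2, KOtBu, THF, 0 °C; then 1, 0 °C to rt
Reagents that add atoms: none
Why: Wittig methylenation of a non-enolisable aromatic aldehyde by the unstabilised ylide should proceed irreversibly through the oxaphosphetane, with the benzyl ethers inert to KOtBu in THF and no stereocentre involved.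

Step 2
Reactants: 5 (1R,4S)-cis-4-acetoxycyclopent-2-en-1-ol
Product: 6 (1S,4S)-4-(formyloxy)cyclopent-2-en-1-yl acetate (trans diester)
Conditions: HCO2H, PPh3, DIAD, THF, −10 °C to rt
Reagents that add atoms: formic acid, O=CO
Why: In this Mitsunobu reaction the hydroxyl is activated as an alkoxyphosphonium ion and displaced by formate in an SN2 step, so the carbinol carbon should invert from R to S (cis to trans) while the acetate-bearing carbon is untouched, the low temperature disfavouring allylic transposition and elimination.

Step 3
Reactants: 6 (1S,4S)-4-(formyloxy)cyclopent-2-en-1-yl acetate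
Product: 7 (1S,4S)-trans-4-acetoxycyclopent-2-en-1-ol
Conditions: KHCO3 (cat.), MeOH, 0 °C to rt, monitored; non-aqueous work-up
Reagents that add atoms: none
Why: Base-catalysed transesterification removes a formate far faster than an acetate, and in the trans ring the freed hydroxyl cannot reach the acetate across the ring, so chemoselective methanolysis should leave the monoacetate with both stereocentres unchanged.

Step 4
Reactants: 7 (1S,4S)-trans-4-acetoxycyclopent-2-en-1-ol; 4 3,4-bis(benzyloxy)styrene (4 equiv)
Product: 8 (1E,3S,5S,6E)-1,7-bis[3,4-bis(benzyloxy)phenyl]-5-hydroxyhepta-1,6-dien-3-yl acetate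
Conditions: second-generation Grubbs catalyst RuCl2(=CHPh)(H2IMes)(PCy3) (5 mol%, two portions), 1,4-benzoquinone (10 mol%), CH2Cl2 (0.3 M in 7), 40 °C, slow Ar sweep
Reagents that add atoms: none
Why: Ring-opening cross-metathesis: the arylidene carbene formed from the catalyst and 4 adds across the ring alkene of 7 in a [2+2] step, cycloreversion of the ruthenacyclobutane opens the five-membered ring to a styryl end and a new alkylidene, and a second molecule of 4 caps that alkylidene while the resulting Ru=CH2 returns to the arylidene with loss of ethylene, so C1=C2 and C6=C7 are made in one operation. The closest known reaction type is ruthenium-carbene ring-opening cross-metathesis of cyclopentenes with terminal alkenes such as styrenes and acrylates. No ring is closed, so no mode of closure arises, and no stereocentre is created: C3 and C5 are allylic spectators that the carbene never touches, and the E geometry expected for aryl-conjugated disubstituted alkenes is in any case erased in step 5. The selectivity needed is ring opening with double capping ahead of self-metathesis of 4, oligomerisation and re-closure of the diene, and it is secured by the fourfold excess of 4 at high concentration, by sweeping out ethylene, by stopping before 4 is exhausted, and by the free allylic hydroxyl of 7, which is left unmasked because hydrogen bonding to a chloride ligand speeds carbene delivery to this doubly hindered, weakly strained alkene. 1,4-Benzoquinone intercepts ruthenium hydrides and so guards against alkene migration and carbinol-to-ketone isomerisation. The acetate needs no positional control, since the two oxygens of the anti diol are homotopic and a 1,3-acyl shift after ring opening would return the same compound.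

Step 5
Reactants: 8 (1E,3S,5S,6E)-1,7-bis[3,4-bis(benzyloxy)phenyl]-5-hydroxyhepta-1,6-dien-3-yl acetate
Product: 9 (3R,5R)-1,7-bis[3,4-bis(benzyloxy)phenyl]-5-hydroxyheptan-3-yl acetate
Conditions: H2 (4 bar), RhCl(PPh3)3 (10 mol%), toluene–EtOH (1:1), rt
Reagents that add atoms: none
Why: Homogeneous hydrogenation with RhCl(PPh3)3 adds H2 to the two disubstituted alkenes through a rhodium dihydride without passing through allyl-metal species, so the allylic C–OAc and C–OH bonds and the benzyl ethers should survive and the stereocentres stay as set.

Step 6
Reactants: 9 (3R,5R)-1,7-bis[3,4-bis(benzyloxy)phenyl]-5-hydroxyheptan-3-yl acetate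
Product: 10 (3R,5R)-1,7-bis(3,4-dihydroxyphenyl)-5-hydroxyheptan-3-yl acetate
Conditions: H2 (1 atm), 10% Pd/C, EtOAc–EtOH (3:1), rt; filtration under Ar
Reagents that add atoms: none
Why: Catalytic hydrogenolysis on Pd/C cleaves the four benzyl aryl ethers under neutral conditions in which the aliphatic acetate and the non-benzylic secondary alcohol are inert, so the free catechols should be released without acyl transfer or change at C3 and C5.

Compound list
1 | 3,4-bis(benzyloxy)benzaldehyde | O=Cc1ccc(OCc2ccccc2)c(OCc2ccccc2)c1 | starting material
2 | methyltriphenylphosphonium bromide | [Br-].C[P+](c1ccccc1)(c1ccccc1)c1ccccc1 | starting material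
3 | methylenetriphenylphosphorane | C=P(c1ccccc1)(c1ccccc1)c1ccccc1 | intermediate
4 | 3,4-bis(benzyloxy)styrene | C=Cc1ccc(OCc2ccccc2)c(OCc2ccccc2)c1 | intermediate
5 | (1R,4S)-cis-4-acetoxycyclopent-2-en-1-ol | CC(=O)O[C@@H]1C=C[C@H](O)C1 | starting material
6 | (1S,4S)-4-(formyloxy)cyclopent-2-en-1-yl acetate | CC(=O)O[C@@H]1C=C[C@@H](OC=O)C1 | intermediate
7 | (1S,4S)-trans-4-acetoxycyclopent-2-en-1-ol | CC(=O)O[C@@H]1C=C[C@@H](O)C1 | intermediate
8 | (1E,3S,5S,6E)-1,7-bis[3,4-bis(benzyloxy)phenyl]-5-hydroxyhepta-1,6-dien-3-yl acetate | CC(=O)O[C@H](/C=C/c1ccc(OCc2ccccc2)c(OCc2ccccc2)c1)C[C@H](O)/C=C/c1ccc(OCc2ccccc2)c(OCc2ccccc2)c1 | intermediate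
9 | (3R,5R)-1,7-bis[3,4-bis(benzyloxy)phenyl]-5-hydroxyheptan-3-yl acetate | CC(=O)O[C@H](CCc1ccc(OCc2ccccc2)c(OCc2ccccc2)c1)C[C@H](O)CCc1ccc(OCc2ccccc2)c(OCc2ccccc2)c1 | intermediate
10 | (3R,5R)-1,7-bis(3,4-dihydroxyphenyl)-5-hydroxyheptan-3-yl acetate | CC(=O)O[C@H](CCc1ccc(O)c(O)c1)C[C@H](O)CCc1ccc(O)c(O)c1 | target

Total step count: 6. Longest linear sequence: 5 steps (steps 2 to 6, from compound 5).

Steps most likely to fail

1. Step 4. The weakly strained ring alkene, hindered on both faces, may engage the carbene too slowly, so that 4 is consumed by self-metathesis. The diene may also re-close with extrusion of the stilbene once 4 runs low, and hydride-induced isomerisation of the allylic carbinol is possible.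
Fallback, setting out from compound 6 and coming back at compound 9: the ring alkene is cleaved oxidatively and the two styryl bonds are made by olefination instead of metathesis. Ozonolysis of 6 (O3, CH2Cl2, −78 °C; then PPh3) should give (2S,4S)-2-acetoxy-4-(formyloxy)pentanedial F1. [3,4-Bis(benzyloxy)benzyl]triphenylphosphonium chloride F2, made from commercial 3,4-bis(benzyloxy)benzyl chloride and PPh3 in hot toluene, is deprotonated with NaN(SiMe3)2 in THF at −78 °C to [3,4-bis(benzyloxy)benzylidene]triphenylphosphorane F3. Double Wittig olefination of F1 at low temperature should then give (3S,5S)-1,7-bis[3,4-bis(benzyloxy)phenyl]-5-(formyloxy)hepta-1,6-dien-3-yl acetate F4 as a mixture of alkene isomers, which does not matter. Hydrogenation under the conditions of step 5 should give (3R,5R)-1,7-bis[3,4-bis(benzyloxy)phenyl]-5-(formyloxy)heptan-3-yl acetate F5, and formate methanolysis under the conditions of step 3 returns 9.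

2. Step 5. Hydrogen uptake at the hindered, aryl-conjugated alkenes may be slow, giving rhodium time to isomerise the allylic carbinol to a ketone or to erode the allylic C–O bonds.
Fallback, setting out from compound 8 and coming back at compound 9: metal-catalysed hydrogenation is abandoned for metal-free, concerted hydrogen transfer from diimide (2-nitrobenzenesulfonylhydrazide, Et3N, CH2Cl2, rt, repeated charges). Diimide cannot cleave C–O bonds or isomerise the alcohol and leaves benzyl ethers and the acetate alone; no new compound arises (F0).

3. Step 3. The acetate may be methanolysed alongside the formate, and the small, water-soluble, rather volatile alcohol may be lost on isolation.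
Fallback, setting out from compound 5 and coming back at compound 7: the temporary ester is changed to one removed by a mechanism the acetate cannot follow. Mitsunobu inversion of 5 with chloroacetic acid (PPh3, DIAD, THF, 0 °C) should give (1S,4S)-4-acetoxycyclopent-2-en-1-yl chloroacetate F6. Thiourea with NaHCO3 in EtOH at 55 °C then alkylates at the CH2Cl group and cyclises onto the chloroacetyl carbonyl, releasing 7 with the acetate untouched.

Further compounds
F1 | step 4 | (2S,4S)-2-acetoxy-4-(formyloxy)pentanedial | CC(=O)O[C@H](C=O)C[C@H](OC=O)C=O
F2 | step 4 | [3,4-bis(benzyloxy)benzyl]triphenylphosphonium chloride | [Cl-].c1ccc(cc1)[P+](Cc1ccc(OCc2ccccc2)c(OCc2ccccc2)c1)(c1ccccc1)c1ccccc1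
F3 | step 4 | [3,4-bis(benzyloxy)benzylidene]triphenylphosphorane | c1ccc(cc1)P(=Cc1ccc(OCc2ccccc2)c(OCc2ccccc2)c1)(c1ccccc1)c1ccccc1
F4 | step 4 | (3S,5S)-1,7-bis[3,4-bis(benzyloxy)phenyl]-5-(formyloxy)hepta-1,6-dien-3-yl acetate, mixture of alkene isomers | CC(=O)O[C@H](C=Cc1ccc(OCc2ccccc2)c(OCc2ccccc2)c1)C[C@H](OC=O)C=Cc1ccc(OCc2ccccc2)c(OCc2ccccc2)c1
F5 | step 4 | (3R,5R)-1,7-bis[3,4-bis(benzyloxy)phenyl]-5-(formyloxy)heptan-3-yl acetate | CC(=O)O[C@H](CCc1ccc(OCc2ccccc2)c(OCc2ccccc2)c1)C[C@H](OC=O)CCc1ccc(OCc2ccccc2)c(OCc2ccccc2)c1
F0 | step 5 | none | none
F6 | step 3 | (1S,4S)-4-acetoxycyclopent-2-en-1-yl chloroacetate | CC(=O)O[C@@H]1C=C[C@@H](OC(=O)CCl)C1
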